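**Retrosynthetic overview**
1. Target 25 ⇒ silyl ether 24 ⇒ C5–O bond by palladium-catalysed allylic C–H acyloxylation of methylidene-hydrindanone 20 with acid 23 (last fragment union).
2. 20 ⇒ 3β-alcohol 17 + acid 19 (Mitsunobu, inversion at C3); 17 ⇒ ketone 15 (enolate hydroxylation).
3. 15 ⇒ diazoketone 13 by rhodium-carbenoid C–H insertion (C3–C3a bond); the five-membered ring is closed last, onto the finished six-membered ring.
4. 13 ⇒ (S)-cryptone 4 + silyl ketene acetal 8 (Mukaiyama–Michael, C7a–C1 bond), then Wittig methylenation and diazomethane homologation.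
5. 4 ⇐ isovaleraldehyde + methyl vinyl ketone (six-membered ring first); 8 ⇐ (R)-3-hydroxybutanoic acid; 19 ⇐ tiglic acid; 23 ⇐ ethyl but-2-ynoate.

Assumption: ring atoms are numbered as in indan-2-one (C1, C2 = ketone, C3, C3a, C4–C7, C7a) in every name; β is the face of H-3a, α the face of H-7a.
Assumption: 1, 2, 5, 18 and 21 are catalogue chemicals; silyl chlorides, the Wittig salt, diazomethane and the oxaziridine are reagents.

**Step 1**
Reactants: 1 3-methylbutanal (isovaleraldehyde); 2 but-3-en-2-one (methyl vinyl ketone)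
Product: 3 (2S)-5-oxo-2-(propan-2-yl)hexanal
Conditions: (S)-α,α-diphenylprolinol trimethylsilyl ether (5 mol %), ethyl 3,4-dihydroxybenzoate (20 mol %), neat, 4 °C
Reagents that add atoms: none
Why: Enamine-catalysed Michael addition; the bulky group of the (S)-catalyst blocks one enamine face, so the new C–C bond sets the (S) centre that becomes C7.

**Step 2**
Reactants: 3 (2S)-5-oxo-2-(propan-2-yl)hexanal
Product: 4 (4S)-4-(propan-2-yl)cyclohex-2-en-1-one ((S)-cryptone)
Conditions: LiOH (0.1 equiv), i-PrOH, rt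
Reagents that add atoms: none
Why: Intramolecular aldol condensation (closing stage of a Robinson annulation) forms the six-membered ring; mild catalytic base limits erosion of the stereocentre.

**Step 3**
Reactants: 5 (3R)-3-hydroxybutanoic acid
Product: 6 tert-butyldimethylsilyl (3R)-3-[(tert-butyldimethylsilyl)oxy]butanoate
Conditions: t-BuMe2SiCl (2.3 equiv), imidazole (4.6 equiv), DMF, rt
Reagents that add atoms: tert-butyldimethylsilyl chloride, CC(C)(C)[Si](C)(C)Cl
Why: Exhaustive silylation gives the silyl ether and silyl ester; the carbinol centre (the future side-chain carbinol) is untouched.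

**Step 4**
Reactants: 6 tert-butyldimethylsilyl (3R)-3-[(tert-butyldimethylsilyl)oxy]butanoate
Product: 8 (3R)-1,3-bis[(tert-butyldimethylsilyl)oxy]-1-[(trimethylsilyl)oxy]but-1-ene, via lithium ester enolate 7 (not isolated)
Conditions: LiN(i-Pr)2 (1.1 equiv), Me3SiCl (1.3 equiv, present from the start), THF, −78 °C
Reagents that add atoms: trimethylsilyl chloride, C[Si](C)(C)Cl
Why: Silyl ketene acetal formation by kinetic α-deprotonation of the silyl ester with in situ O-silylation, which outruns β-elimination of the silyloxy group.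

**Step 5**
Reactants: 4 (4S)-4-(propan-2-yl)cyclohex-2-en-1-one; 8 (3R)-1,3-bis[(tert-butyldimethylsilyl)oxy]-1-[(trimethylsilyl)oxy]but-1-ene
Product: 10 (3R)-3-[(tert-butyldimethylsilyl)oxy]-2-[(1R,2S)-5-oxo-2-(propan-2-yl)cyclohexyl]butanoic acid (both epimers at C-2), via silyl enol ether silyl ester 9 (not isolated)
Conditions: Me3SiOTf (5 mol %), CH2Cl2, −78 °C; then 1 M HCl, THF, 0 °C
Reagents that add atoms: none
Why: Mukaiyama–Michael addition; the ketene acetal adds 1,4 anti to the neighbouring isopropyl group (trans C7a/C7), the α-carbon (future C1) forms as a mixture that is corrected in step 8, and mild acid frees ketone and acid while the secondary silyl ether stays.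

**Step 6**
Reactants: 10 (3R)-3-[(tert-butyldimethylsilyl)oxy]-2-[(1R,2S)-5-oxo-2-(propan-2-yl)cyclohexyl]butanoic acid
Product: 11 (3R)-3-[(tert-butyldimethylsilyl)oxy]-2-[(1R,2S)-5-methylidene-2-(propan-2-yl)cyclohexyl]butanoic acid (both epimers at C-2)
Conditions: Ph3PCH3Br (3.2 equiv), KOt-Bu (3.1 equiv), THF, 0 °C to rt; acidic work-up
Reagents that add atoms: methyltriphenylphosphonium bromide, C[P+](c1ccccc1)(c1ccccc1)c1ccccc1.[Br-]
Why: Wittig methylenation of the ketone (excess ylide tolerates the carboxylate) installs the C4 methylidene; no stereocentre is affected.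

**Step 7**
Reactants: 11 (3R)-3-[(tert-butyldimethylsilyl)oxy]-2-[(1R,2S)-5-methylidene-2-(propan-2-yl)cyclohexyl]butanoic acid
Product: 13 (4R)-4-[(tert-butyldimethylsilyl)oxy]-1-diazo-3-[(1R,2S)-5-methylidene-2-(propan-2-yl)cyclohexyl]pentan-2-one (both epimers at C-3), via acid chloride 12 (not isolated)
Conditions: 1-chloro-N,N,2-trimethylprop-1-en-1-amine (1.2 equiv), CH2Cl2, 0 °C; then CH2N2 (3 equiv), Et2O, 0 °C
Reagents that add atoms: diazomethane, C=[N+]=[N-]
Why: Acylation of diazomethane (first stage of an Arndt–Eistert sequence) through an acid chloride made under neutral conditions; excess diazomethane scavenges HCl, and its carbon becomes C3.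

**Step 8**
Reactants: 13 (4R)-4-[(tert-butyldimethylsilyl)oxy]-1-diazo-3-[(1R,2S)-5-methylidene-2-(propan-2-yl)cyclohexyl]pentan-2-one
Product: 15 (1S,3aR,7S,7aS)-1-[(1R)-1-{[tert-butyl(dimethyl)silyl]oxy}ethyl]-4-methylidene-7-(propan-2-yl)octahydro-2H-inden-2-one, via C1 epimer mixture 14 (not isolated)
Conditions: Rh2(OAc)4 (1 mol %), CH2Cl2, 40 °C, slow addition of 13; then DBU (0.3 equiv), rt
Reagents that add atoms: none
Why: Rhodium-carbenoid 1,5 C–H insertion (Taber cyclopentanone synthesis) of the equatorial side arm into the equatorial C3a–H with retention closes the five-membered ring trans-fused (the axial tertiary C7–H is hindered), and DBU then equilibrates C1 to the more stable α epimer, anti to C7.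

**Step 9**
Reactants: 15 (1S,3aR,7S,7aS)-1-[(1R)-1-{[tert-butyl(dimethyl)silyl]oxy}ethyl]-4-methylidene-7-(propan-2-yl)octahydro-2H-inden-2-one
Product: 17 (1S,3R,3aR,7S,7aS)-1-[(1R)-1-{[tert-butyl(dimethyl)silyl]oxy}ethyl]-3-hydroxy-4-methylidene-7-(propan-2-yl)octahydro-2H-inden-2-one (3β-OH), via potassium enolate 16 (not isolated)
Conditions: KN(SiMe3)2 (1.1 equiv), THF, −78 °C; trans-2-(phenylsulfonyl)-3-phenyloxaziridine (1.3 equiv), −78 °C; AcOH quench
Reagents that add atoms: 2-(phenylsulfonyl)-3-phenyloxaziridine, O=S(=O)(c1ccccc1)N1OC1c1ccccc1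
Why: Kinetic deprotonation at the only α-CH2 (C3) and Davis oxaziridine hydroxylation from the less hindered β face (anti to the 1α side chain and the axial H-7a) give the 3β-alcohol.

**Step 10**
Reactants: 18 (2E)-2-methylbut-2-enoic acid (tiglic acid)
Product: 19 (2R)-2-methylbutanoic acid
Conditions: H2 (4 atm), Ru(OAc)2[(R)-H8-BINAP] (0.5 mol %), MeOH, 20 °C
Reagents that add atoms: none
Why: Noyori-type asymmetric hydrogenation of an α,β-unsaturated acid; the (R)-ligand complex gives the (R)-acid.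

**Step 11**
Reactants: 17 the 3β-alcohol of step 9; 19 (2R)-2-methylbutanoic acid
Product: 20 (1S,3S,3aR,7S,7aS)-1-[(1R)-1-{[tert-butyl(dimethyl)silyl]oxy}ethyl]-4-methylidene-2-oxo-7-(propan-2-yl)octahydro-1H-inden-3-yl (2R)-2-methylbutanoate (3α-ester)
Conditions: PPh3 (1.5 equiv), DIAD (1.5 equiv), toluene, 0 °C to rt
Reagents that add atoms: none
Why: Mitsunobu esterification; SN2 displacement of the carbonyl-activated alkoxyphosphonium by the carboxylate inverts C3 and gives the required, less stable 3α ester under neutral conditions.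

**Step 12**
Reactants: 21 ethyl but-2-ynoate
Product: 22 ethyl (2E)-3-methylpent-2-enoate
Conditions: EtMgBr (1.2 equiv), CuBr·SMe2 (10 mol %), THF, −78 °C; 1 M HCl at −78 °C
Reagents that add atoms: ethylmagnesium bromide, CC[Mg]Br
Why: Copper-catalysed syn carbometalation (conjugate addition) of the ynoate with cold protonation places ethyl cis to H, which is the E ester.

**Step 13**
Reactants: 22 ethyl (2E)-3-methylpent-2-enoate
Product: 23 (2E)-3-methylpent-2-enoic acid
Conditions: LiOH (2 equiv), THF/H2O, rt; then 1 M HCl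
Reagents that add atoms: lithium hydroxide, [Li+].[OH-]
Why: Saponification by acyl–oxygen cleavage; the double-bond geometry is retained.

**Step 14**
Reactants: 20 the 3α-ester of step 11; 23 (2E)-3-methylpent-2-enoic acid
Product: 24 (1S,3S,3aR,5R,7S,7aS)-1-[(1R)-1-{[tert-butyl(dimethyl)silyl]oxy}ethyl]-4-methylidene-3-{[(2R)-2-methylbutanoyl]oxy}-2-oxo-7-(propan-2-yl)octahydro-1H-inden-5-yl (2E)-3-methylpent-2-enoate
Conditions: Pd(OAc)2 (10 mol %), 1,2-bis(phenylsulfinyl)ethane (10 mol %), p-benzoquinone (2 equiv), 23 (3 equiv), 1,4-dioxane, 45 °C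
Reagents that add atoms: none
Why: Proposed new method: a sulfoxide-ligated divalent palladium carboxylate cleaves the axial 5β allylic C–H of the exocyclic 1,1-disubstituted olefin (the only secondary C–H aligned with the π system; the tertiary H-3a is more hindered), and benzoquinone-induced inner-sphere C–O reductive elimination from the π-allylpalladium carboxylate at the ring terminus delivers the acid to the same β face, giving the axial 5β ester with the methylidene retained while benzoquinone returns zerovalent palladium to the divalent state; the closest known chemistry is the branched-selective palladium/bis-sulfoxide allylic C–H esterification of terminal olefins (White type) and the Pd(OAc)2/benzoquinone allylic acetoxylation of cycloalkenes, neither shown for methylidene rings or with this diastereocontrol.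

**Step 15**
Reactants: 24 the silyl ether of step 14
Product: 25 (1S,3S,3aR,5R,7S,7aS)-1-[(1R)-1-hydroxyethyl]-4-methylidene-3-{[(2R)-2-methylbutanoyl]oxy}-2-oxo-7-(propan-2-yl)octahydro-1H-inden-5-yl (2E)-3-methylpent-2-enoate (CNP0224363.2)
Conditions: HF·pyridine, THF/pyridine, 0 °C to rt
Reagents that add atoms: none
Why: Fluoride desilylation under mildly acidic conditions leaves both esters, the β-hydroxy ketone and the epimerisable C3 centre untouched.

**Compound list**
1 | 3-methylbutanal | CC(C)CC=O | starting material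
2 | but-3-en-2-one | CC(=O)C=C | starting material
3 | (2S)-5-oxo-2-(propan-2-yl)hexanal | O=C[C@H](C(C)C)CCC(C)=O | intermediate
4 | (4S)-4-(propan-2-yl)cyclohex-2-en-1-one | O=C1C=C[C@H](C(C)C)CC1 | intermediate
5 | (3R)-3-hydroxybutanoic acid | OC(=O)C[C@@H](C)O | starting material
6 | tert-butyldimethylsilyl (3R)-3-[(tert-butyldimethylsilyl)oxy]butanoate | CC(C)(C)[Si](C)(C)OC(=O)C[C@@H](C)O[Si](C)(C)C(C)(C)C | intermediate
7 | lithium enolate of 6 | C(=C([O-])O[Si](C)(C)C(C)(C)C)[C@@H](C)O[Si](C)(C)C(C)(C)C.[Li+] | intermediate (not isolated)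
8 | (3R)-1,3-bis[(tert-butyldimethylsilyl)oxy]-1-[(trimethylsilyl)oxy]but-1-ene | C(=C(O[Si](C)(C)C)O[Si](C)(C)C(C)(C)C)[C@@H](C)O[Si](C)(C)C(C)(C)C | intermediate
9 | tert-butyldimethylsilyl (3R)-3-[(tert-butyldimethylsilyl)oxy]-2-[(1S,6S)-6-(propan-2-yl)-3-[(trimethylsilyl)oxy]cyclohex-2-en-1-yl]butanoate (both C-2 epimers) | C[Si](C)(C)OC1=C[C@@H](C([C@@H](C)O[Si](C)(C)C(C)(C)C)C(=O)O[Si](C)(C)C(C)(C)C)[C@H](C(C)C)CC1 | intermediate (not isolated)
10 | (3R)-3-[(tert-butyldimethylsilyl)oxy]-2-[(1R,2S)-5-oxo-2-(propan-2-yl)cyclohexyl]butanoic acid (both C-2 epimers) | O=C1C[C@@H](C([C@@H](C)O[Si](C)(C)C(C)(C)C)C(=O)O)[C@H](C(C)C)CC1 | intermediate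
11 | (3R)-3-[(tert-butyldimethylsilyl)oxy]-2-[(1R,2S)-5-methylidene-2-(propan-2-yl)cyclohexyl]butanoic acid (both C-2 epimers) | C=C1C[C@@H](C([C@@H](C)O[Si](C)(C)C(C)(C)C)C(=O)O)[C@H](C(C)C)CC1 | intermediate
12 | (3R)-3-[(tert-butyldimethylsilyl)oxy]-2-[(1R,2S)-5-methylidene-2-(propan-2-yl)cyclohexyl]butanoyl chloride | C=C1C[C@@H](C([C@@H](C)O[Si](C)(C)C(C)(C)C)C(=O)Cl)[C@H](C(C)C)CC1 | intermediate (not isolated)
13 | (4R)-4-[(tert-butyldimethylsilyl)oxy]-1-diazo-3-[(1R,2S)-5-methylidene-2-(propan-2-yl)cyclohexyl]pentan-2-one (both C-3 epimers) | C=C1C[C@@H](C([C@@H](C)O[Si](C)(C)C(C)(C)C)C(=O)C=[N+]=[N-])[C@H](C(C)C)CC1 | intermediate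
14 | (3aR,7S,7aS)-1-[(1R)-1-{[tert-butyl(dimethyl)silyl]oxy}ethyl]-4-methylidene-7-(propan-2-yl)octahydro-2H-inden-2-one (1α/1β mixture) | C=C1[C@H]2[C@@H](C([C@@H](C)O[Si](C)(C)C(C)(C)C)C(=O)C2)[C@H](C(C)C)CC1 | intermediate (not isolated)
15 | (1S,3aR,7S,7aS)-1-[(1R)-1-{[tert-butyl(dimethyl)silyl]oxy}ethyl]-4-methylidene-7-(propan-2-yl)octahydro-2H-inden-2-one | C=C1[C@H]2[C@@H]([C@@H]([C@@H](C)O[Si](C)(C)C(C)(C)C)C(=O)C2)[C@H](C(C)C)CC1 | intermediate
16 | potassium C2–C3 enolate of 15 | C=C1[C@H]2[C@@H]([C@@H]([C@@H](C)O[Si](C)(C)C(C)(C)C)C([O-])=C2)[C@H](C(C)C)CC1.[K+] | intermediate (not isolated)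
17 | (1S,3R,3aR,7S,7aS)-1-[(1R)-1-{[tert-butyl(dimethyl)silyl]oxy}ethyl]-3-hydroxy-4-methylidene-7-(propan-2-yl)octahydro-2H-inden-2-one | C=C1[C@H]2[C@@H]([C@@H]([C@@H](C)O[Si](C)(C)C(C)(C)C)C(=O)[C@@H]2O)[C@H](C(C)C)CC1 | intermediate
18 | (2E)-2-methylbut-2-enoic acid | C/C=C(\C)C(=O)O | starting material
19 | (2R)-2-methylbutanoic acid | OC(=O)[C@H](C)CC | intermediate
20 | (1S,3S,3aR,7S,7aS)-1-[(1R)-1-{[tert-butyl(dimethyl)silyl]oxy}ethyl]-4-methylidene-2-oxo-7-(propan-2-yl)octahydro-1H-inden-3-yl (2R)-2-methylbutanoate | C=C1[C@H]2[C@@H]([C@@H]([C@@H](C)O[Si](C)(C)C(C)(C)C)C(=O)[C@H]2OC(=O)[C@H](C)CC)[C@H](C(C)C)CC1 | intermediate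
21 | ethyl but-2-ynoate | CCOC(=O)C#CC | starting material
22 | ethyl (2E)-3-methylpent-2-enoate | CCOC(=O)/C=C(\C)CC | intermediate
23 | (2E)-3-methylpent-2-enoic acid | OC(=O)/C=C(\C)CC | intermediate
24 | (1S,3S,3aR,5R,7S,7aS)-1-[(1R)-1-{[tert-butyl(dimethyl)silyl]oxy}ethyl]-4-methylidene-3-{[(2R)-2-methylbutanoyl]oxy}-2-oxo-7-(propan-2-yl)octahydro-1H-inden-5-yl (2E)-3-methylpent-2-enoate | C=C1[C@H]2[C@@H]([C@@H]([C@@H](C)O[Si](C)(C)C(C)(C)C)C(=O)[C@H]2OC(=O)[C@H](C)CC)[C@H](C(C)C)C[C@H]1OC(=O)/C=C(\C)CC | intermediate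
25 | (1S,3S,3aR,5R,7S,7aS)-1-[(1R)-1-hydroxyethyl]-4-methylidene-3-{[(2R)-2-methylbutanoyl]oxy}-2-oxo-7-(propan-2-yl)octahydro-1H-inden-5-yl (2E)-3-methylpent-2-enoate | C=C1[C@H]2[C@@H]([C@@H]([C@@H](C)O)C(=O)[C@H]2OC(=O)[C@H](C)CC)[C@H](C(C)C)C[C@H]1OC(=O)/C=C(\C)CC | target

**Step count**
Total: 15 steps. Longest linear sequence: 10 steps (1, 2, 5, 6, 7, 8, 9, 11, 14, 15; the arm 3, 4, 5 onward is equally long), which is two thirds of the total.

**Steps most likely to fail**

Step 14 (the proposed new C–H acyloxylation). It may give the primary ester at the exocyclic carbon, migrate the olefin into the ring, or not convert. The fallback is known chemistry and sets out from 20. Allylic oxidation with SeO2 (0.5 equiv) and t-BuOOH in CH2Cl2 at rt (ene reaction, then 2,3-sigmatropic shift) attacks the ring CH2 in preference to the ring-fusion CH and delivers oxygen axially. It gives (1S,3S,3aR,5R,7S,7aS)-1-[(1R)-1-{[tert-butyl(dimethyl)silyl]oxy}ethyl]-5-hydroxy-4-methylidene-2-oxo-7-(propan-2-yl)octahydro-1H-inden-3-yl (2R)-2-methylbutanoate F1. Steglich esterification of F1 with acid 23 (EDC·HCl, DMAP, CH2Cl2, 0 °C) then gives 24, where the route is rejoined.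

Step 8 (carbenoid C–H insertion). Insertion could go into the tertiary C7–H, the silyl ether oxygen could form an ylide, or the methylidene could be cyclopropanated.

Step 11 (Mitsunobu inversion at a hindered α-hydroxy ketone). Displacement from the α face may be slow, or elimination may compete. The fallback makes a C–Br bond first and sets out from ketone 15. Enolate 16 (KN(SiMe3)2, THF, −78 °C) is brominated with N-bromosuccinimide from the β face to give (1S,3R,3aR,7S,7aR)-3-bromo-1-[(1R)-1-{[tert-butyl(dimethyl)silyl]oxy}ethyl]-4-methylidene-7-(propan-2-yl)octahydro-2H-inden-2-one F2. Acid 19 and Cs2CO3 give cesium (2R)-2-methylbutanoate F3. SN2 displacement of the α-bromo ketone F2 by F3 (DMF, 0 °C) inverts C3 and gives 20, where the route is rejoined.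

**Further compounds**
F1 | step 14 | (1S,3S,3aR,5R,7S,7aS)-1-[(1R)-1-{[tert-butyl(dimethyl)silyl]oxy}ethyl]-5-hydroxy-4-methylidene-2-oxo-7-(propan-2-yl)octahydro-1H-inden-3-yl (2R)-2-methylbutanoate | C=C1[C@H]2[C@@H]([C@@H]([C@@H](C)O[Si](C)(C)C(C)(C)C)C(=O)[C@H]2OC(=O)[C@H](C)CC)[C@H](C(C)C)C[C@H]1O
F2 | step 11 | (1S,3R,3aR,7S,7aR)-3-bromo-1-[(1R)-1-{[tert-butyl(dimethyl)silyl]oxy}ethyl]-4-methylidene-7-(propan-2-yl)octahydro-2H-inden-2-one | C=C1[C@H]2[C@@H]([C@@H]([C@@H](C)O[Si](C)(C)C(C)(C)C)C(=O)[C@@H]2Br)[C@H](C(C)C)CC1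
F3 | step 11 | cesium (2R)-2-methylbutanoate | [Cs+].[O-]C(=O)[C@H](C)CC
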